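**Plan**
1. Numbering: chain C1 (CO2H) to C9 as in the target name; furan O1, C2 (aryl), C3, C4 (chain), C5. Retrosynthesis: furan C5–H goes back to a lactone carbonyl, the C3=C4 bond of that butenolide is cut by ring-closing metathesis, then the ester C–O bond, which gives aryl vinyl carbinol 18 and 2-substituted acrylic acid 14.
2. Acid 14 is cut at the bond from chain C5 to the acrylate α-carbon (malonate Michael addition), at C7=C8 and C5=C6 (two Wittig reactions) and at the exocyclic methylene (Mannich methylenation), back to aldehyde 4 from anhydride 1.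
3. Forward: C1–C5, then C6–C7, the malonate carbons (later furan C4 and C5), C8 with its methyl groups and the methylene are added in that order; esterification joins the arene; the one new ring closes in step 12 and is aromatised in step 13; deprotection is last.
4. Enabling feature: the 2-aryl-4-alkylfuran has hydrogen on C3 next to chain-bearing C4, so the C3=C4 edge maps onto metathesis of a vinyl group with a 1,1-disubstituted acrylate alkene, while O1, aryl-bearing C2 and C5 are already joined in an ester of an aryl vinyl carbinol.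
5. Stereochemistry: C3 (R) from catalytic desymmetrisation of the meso anhydride; chain C5 (S) from catalyst-controlled iminium Michael addition; the carbinol centre is racemic and is erased on aromatisation.
6. Aryl silyl ethers and a tert-butyl ester are used so that the end game needs no protic acid, which would cyclise the prenyl alkene onto furan C5.

Key step: step 12

Assumption: of the two pseudo-enantiomeric anthraquinone-bridged dihydrocinchona catalysts, (DHQD)2AQN is taken to open anhydride 1 to the (S)-hemiester 2; should the sense be the reverse, (DHQ)2AQN replaces it and nothing else changes.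

**Route**

Step 1
Reactants: 1 3-methylglutaric anhydride
Product: 2 (3S)-5-methoxy-3-methyl-5-oxopentanoic acid
Conditions: MeOH (10 equiv), hydroquinidine anthraquinone-1,4-diyl diether [(DHQD)2AQN, 10 mol%], Et2O, −40 °C
Reagents that add atoms: methanol, SMILES CO
Why: Alkaloid-catalysed alcoholysis of a meso anhydride (desymmetrisation), in which the quinuclidine nitrogen of the catalyst activates methanol as a general base and delivers it to one of the two enantiotopic carbonyl groups, which sets C3 (the opened carbonyl becomes the methyl ester, the later C5 end).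

Step 2
Reactants: 2 (3S)-5-methoxy-3-methyl-5-oxopentanoic acid
Product: 3 1-tert-butyl 5-methyl (3R)-3-methylpentanedioate
Conditions: tert-butyl 2,2,2-trichloroacetimidate (2 equiv), BF3·OEt2 (cat.), CH2Cl2–cyclohexane, rt
Reagents that add atoms: tert-butyl 2,2,2-trichloroacetimidate, SMILES CC(C)(C)OC(=N)C(Cl)(Cl)Cl
Why: Acid-catalysed O-alkylation of a carboxylic acid by a trichloroacetimidate transfers the tert-butyl group under conditions that leave the methyl ester and the C3 centre untouched (the descriptor changes from S to R only because the ester priorities change).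

Step 3
Reactants: 3 1-tert-butyl 5-methyl (3R)-3-methylpentanedioate
Product: 4 tert-butyl (3R)-3-methyl-5-oxopentanoate
Conditions: iBu2AlH (1.05 equiv), CH2Cl2, −78 °C; then MeOH, aq. potassium sodium tartrate
Reagents that add atoms: none
Why: Partial ester reduction, in which iBu2AlH adds once to the unhindered methyl ester at −78 °C and the aluminium hemiacetal survives until work-up, while the bulky tert-butyl ester is not attacked, so only the C5 carbonyl becomes the aldehyde.

Step 4
Reactants: 4 tert-butyl (3R)-3-methyl-5-oxopentanoate; 5 (triphenylphosphoranylidene)acetaldehyde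
Product: 6 tert-butyl (3R,5E)-3-methyl-7-oxohept-5-enoate
Conditions: 5 (1.1 equiv), toluene, 70 °C
Reagents that add atoms: none
Why: Wittig olefination with the stabilised formyl ylide homologates the saturated aldehyde by two carbons to the (E)-enal, the geometry favoured by a stabilised ylide, and the less electrophilic enal product reacts further only slowly.

Step 5
Reactants: 6 tert-butyl (3R,5E)-3-methyl-7-oxohept-5-enoate; 7 dimethyl malonate
Product: 8 dimethyl 2-[(3S,5R)-7-(tert-butoxy)-5-methyl-1,7-dioxoheptan-3-yl]propanedioate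
Conditions: 7 (2 equiv), (R)-2-{bis[3,5-bis(trifluoromethyl)phenyl](trimethylsilyloxy)methyl}pyrrolidine (10 mol%), EtOH, 0 °C → rt
Reagents that add atoms: none
Why: Iminium-ion organocatalysis (Michael addition of a malonate to an enal), in which the (E)-iminium ion of 6 is shielded on one face by the diaryl(silyloxy)methyl group of the (R)-pyrrolidine, so the malonate adds to the open face of chain C5 and sets (5S) under catalyst control, the remote C3 centre having no say.

Step 6
Reactants: 8 dimethyl 2-[(3S,5R)-7-(tert-butoxy)-5-methyl-1,7-dioxoheptan-3-yl]propanedioate; 9 isopropyltriphenylphosphonium iodide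
Product: 11 dimethyl 2-[(5S,7R)-9-(tert-butoxy)-2,7-dimethyl-9-oxonon-2-en-5-yl]propanedioate, via phosphorus ylide 10 (not isolated)
Conditions: 9 (2.2 equiv), NaN(SiMe3)2 (2.1 equiv), THF, 0 °C; then 8, −78 → 0 °C
Reagents that add atoms: none
Why: Wittig olefination with the non-stabilised isopropylidene ylide turns the aldehyde into the trisubstituted prenyl alkene, addition to the aldehyde at −78 °C being faster than proton transfer from the hindered malonate C–H, and the second equivalent of ylide covers any that is quenched that way.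

Step 7
Reactants: 11 dimethyl 2-[(5S,7R)-9-(tert-butoxy)-2,7-dimethyl-9-oxonon-2-en-5-yl]propanedioate
Product: 12 2-[(5S,7R)-9-(tert-butoxy)-2,7-dimethyl-9-oxonon-2-en-5-yl]propanedioic acid
Conditions: KOH (6 equiv), MeOH–H2O, 45 °C; then 1 M aq. HCl to pH 2, 0 °C
Reagents that add atoms: potassium hydroxide, SMILES [K+].[OH-]
Why: Saponification, in which hydroxide cleaves both methyl esters by acyl–oxygen fission whereas the tert-butyl ester is too hindered to react, and cold acidification gives the malonic acid without decarboxylation.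

Step 8
Reactants: 12 2-[(5S,7R)-9-(tert-butoxy)-2,7-dimethyl-9-oxonon-2-en-5-yl]propanedioic acid
Product: 14 (3S,5R)-7-(tert-butoxy)-5-methyl-3-(3-methylbut-2-en-1-yl)-2-methylidene-7-oxoheptanoic acid, via Mannich base 13 (not isolated)
Conditions: (CH2O)n (2 equiv), Et2NH (1.5 equiv), EtOAc, reflux
Reagents that add atoms: formaldehyde (from paraformaldehyde), SMILES C=O
Why: Mannich reaction of the malonic acid with the iminium ion from formaldehyde and diethylamine, followed by decarboxylative elimination of the amine (Knoevenagel–Doebner-type α-methylenation), gives the 2-substituted acrylic acid, and chain C5 has no acidic hydrogen and keeps its configuration.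

Step 9
Reactants: 15 2,5-dihydroxybenzaldehyde
Product: 16 2,5-bis(tert-butyldimethylsilyloxy)benzaldehyde
Conditions: tBuMe2SiCl (2.5 equiv), imidazole (5 equiv), DMF, rt
Reagents that add atoms: tert-butyldimethylsilyl chloride, SMILES CC(C)(C)[Si](C)(C)Cl
Why: Silylation of both phenols with the silyl chloride and imidazole gives aryl silyl ethers that should tolerate the Grignard reagent, the ruthenium alkylidene and the hydride, and that come off later with fluoride.

Step 10
Reactants: 16 2,5-bis(tert-butyldimethylsilyloxy)benzaldehyde; 17 vinylmagnesium bromide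
Product: 18 1-[2,5-bis(tert-butyldimethylsilyloxy)phenyl]prop-2-en-1-ol (racemic)
Conditions: CH2=CHMgBr (1.3 equiv), THF, −78 °C; then satd aq. NH4Cl at −78 °C
Reagents that add atoms: none
Why: Grignard 1,2-addition of the vinyl nucleophile to the aldehyde gives the aryl vinyl carbinol as a racemate, which is acceptable because this centre becomes furan C2, and the cold quench keeps the magnesium alkoxide from taking over the neighbouring silyl group.

Step 11
Reactants: 14 (3S,5R)-7-(tert-butoxy)-5-methyl-3-(3-methylbut-2-en-1-yl)-2-methylidene-7-oxoheptanoic acid; 18 1-[2,5-bis(tert-butyldimethylsilyloxy)phenyl]prop-2-en-1-ol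
Product: 20 7-tert-butyl 1-{1-[2,5-bis(tert-butyldimethylsilyloxy)phenyl]prop-2-en-1-yl} (3S,5R)-5-methyl-3-(3-methylbut-2-en-1-yl)-2-methylideneheptanedioate (both carbinol epimers), via mixed anhydride 19 (not isolated)
Conditions: 2,4,6-Cl3C6H2COCl, Et3N, THF, 0 °C → rt; then 18, 4-(dimethylamino)pyridine, toluene, rt
Reagents that add atoms: none
Why: Yamaguchi esterification, in which 4-(dimethylamino)pyridine attacks the mixed anhydride at the less hindered acryloyl carbonyl and the acylpyridinium ion acylates the hindered secondary alcohol, while the acid has no α-hydrogen and chain C5 cannot epimerise.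

Step 12
Reactants: 20 7-tert-butyl 1-{1-[2,5-bis(tert-butyldimethylsilyloxy)phenyl]prop-2-en-1-yl} (3S,5R)-5-methyl-3-(3-methylbut-2-en-1-yl)-2-methylideneheptanedioate
Product: 21 tert-butyl (3R,5S)-5-{5-[2,5-bis(tert-butyldimethylsilyloxy)phenyl]-2-oxo-2,5-dihydrofuran-3-yl}-3,8-dimethylnon-7-enoate (both epimers at ring C5)
Conditions: second-generation Grubbs catalyst (H2IMes)(PCy3)Cl2Ru=CHPh (10 mol%, two portions), toluene (3 mM), 80 °C, argon sparge
Reagents that add atoms: none
Why: The benzylidene catalyst exchanges onto the vinyl group of 20, the only monosubstituted alkene, and the resulting ruthenium alkylidene adds across the 1,1-disubstituted acrylate alkene to a ruthenacyclobutane, whose cycloreversion forms the C3=C4 bond and a ruthenium methylidene that leaves as ethene. The closest known reaction type is ring-closing metathesis of allylic esters of 2-substituted acrylic acids to 3-substituted butenolides. The one ring closes as a five-membered unsaturated lactone by intramolecular [2+2] cycloaddition and cycloreversion, with the new double bond endocyclic and both ring C–O bonds already present, so the 2,4-pattern of the later furan is fixed by the ester. No stereocentre is created, the C3 and C5 centres of the chain are not involved, and the carbinol centre is carried as both epimers because it becomes sp2 in step 13. The step needs chemoselectivity among three alkenes and against dimerisation: the trisubstituted prenyl alkene reacts far more slowly and could only close an eight-membered ring, and high dilution with removal of ethene favours five-membered closure over cross-metathesis of two vinyl groups.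

Step 13
Reactants: 21 tert-butyl (3R,5S)-5-{5-[2,5-bis(tert-butyldimethylsilyloxy)phenyl]-2-oxo-2,5-dihydrofuran-3-yl}-3,8-dimethylnon-7-enoate
Product: 23 tert-butyl (3R,5S)-5-{5-[2,5-bis(tert-butyldimethylsilyloxy)phenyl]furan-3-yl}-3,8-dimethylnon-7-enoate, via lactol 22 (not isolated)
Conditions: iBu2AlH (1.3 equiv), CH2Cl2, −78 °C; then 1 M aq. HCl, 0 °C → rt
Reagents that add atoms: none
Why: Butenolide-to-furan conversion, in which iBu2AlH adds once to the lactone carbonyl at −78 °C, where the tert-butyl ester does not react, and on acidification the lactol loses water by way of the oxocarbenium ion and the doubly activated C–H next to the arene to give the aromatic furan.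

Step 14
Reactants: 23 tert-butyl (3R,5S)-5-{5-[2,5-bis(tert-butyldimethylsilyloxy)phenyl]furan-3-yl}-3,8-dimethylnon-7-enoate
Product: 25 (3R,5S)-5-{5-[2,5-bis(tert-butyldimethylsilyloxy)phenyl]furan-3-yl}-3,8-dimethylnon-7-enoic acid, via trimethylsilyl ester 24 (not isolated)
Conditions: Me3SiOTf (4 equiv), 2,6-lutidine (6 equiv), CH2Cl2, 0 °C → rt; then pH 5 phosphate buffer
Reagents that add atoms: none
Why: Silyl triflate-mediated cleavage of a tert-butyl ester, in which silylation of the carbonyl oxygen is followed by loss of the tert-butyl cation that 2,6-lutidine converts to isobutene, so no protic acid is present that could protonate the prenyl alkene and cyclise it onto furan C5, the silyl ester is hydrolysed on work-up and the aryl silyl ethers stay.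

Step 15
Reactants: 25 (3R,5S)-5-{5-[2,5-bis(tert-butyldimethylsilyloxy)phenyl]furan-3-yl}-3,8-dimethylnon-7-enoic acid
Product: 26 (3R,5S)-5-[5-(2,5-dihydroxyphenyl)furan-3-yl]-3,8-dimethylnon-7-enoic acid (CNP0531232.1)
Conditions: Bu4NF (2.5 equiv), AcOH (3 equiv), degassed THF, 0 °C, argon
Reagents that add atoms: none
Why: Fluoride-induced desilylation of the two aryl silyl ethers, buffered with acetic acid so that the hydroquinone stays protonated and is not oxidised to the quinone, and no stereocentre is touched.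

**Compound list**
1 | 3-methylglutaric anhydride (4-methyloxane-2,6-dione) | CC1CC(=O)OC(=O)C1 | starting material
2 | (3S)-5-methoxy-3-methyl-5-oxopentanoic acid | COC(=O)C[C@@H](C)CC(=O)O | intermediate
3 | 1-tert-butyl 5-methyl (3R)-3-methylpentanedioate | COC(=O)C[C@@H](C)CC(=O)OC(C)(C)C | intermediate
4 | tert-butyl (3R)-3-methyl-5-oxopentanoate | O=CC[C@@H](C)CC(=O)OC(C)(C)C | intermediate
5 | (triphenylphosphoranylidene)acetaldehyde | O=CC=P(c1ccccc1)(c1ccccc1)c1ccccc1 | starting material
6 | tert-butyl (3R,5E)-3-methyl-7-oxohept-5-enoate | O=C/C=C/C[C@@H](C)CC(=O)OC(C)(C)C | intermediate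
7 | dimethyl malonate | COC(=O)CC(=O)OC | starting material
8 | dimethyl 2-[(3S,5R)-7-(tert-butoxy)-5-methyl-1,7-dioxoheptan-3-yl]propanedioate | O=CC[C@H](C[C@@H](C)CC(=O)OC(C)(C)C)C(C(=O)OC)C(=O)OC | intermediate
9 | isopropyltriphenylphosphonium iodide | CC(C)[P+](c1ccccc1)(c1ccccc1)c1ccccc1.[I-] | starting material
10 | propan-2-ylidene(triphenyl)phosphorane (phosphorus ylide) | CC(C)=P(c1ccccc1)(c1ccccc1)c1ccccc1 | intermediate
11 | dimethyl 2-[(5S,7R)-9-(tert-butoxy)-2,7-dimethyl-9-oxonon-2-en-5-yl]propanedioate | CC(C)=CC[C@H](C[C@@H](C)CC(=O)OC(C)(C)C)C(C(=O)OC)C(=O)OC | intermediate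
12 | 2-[(5S,7R)-9-(tert-butoxy)-2,7-dimethyl-9-oxonon-2-en-5-yl]propanedioic acid | CC(C)=CC[C@H](C[C@@H](C)CC(=O)OC(C)(C)C)C(C(=O)O)C(=O)O | intermediate
13 | 2-[(diethylamino)methyl]-2-[(5S,7R)-9-(tert-butoxy)-2,7-dimethyl-9-oxonon-2-en-5-yl]propanedioic acid (Mannich base) | CC(C)=CC[C@H](C[C@@H](C)CC(=O)OC(C)(C)C)C(CN(CC)CC)(C(=O)O)C(=O)O | intermediate
14 | (3S,5R)-7-(tert-butoxy)-5-methyl-3-(3-methylbut-2-en-1-yl)-2-methylidene-7-oxoheptanoic acid | CC(C)=CC[C@H](C[C@@H](C)CC(=O)OC(C)(C)C)C(=C)C(=O)O | intermediate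
15 | 2,5-dihydroxybenzaldehyde | O=Cc1cc(O)ccc1O | starting material
16 | 2,5-bis(tert-butyldimethylsilyloxy)benzaldehyde | O=Cc1cc(O[Si](C)(C)C(C)(C)C)ccc1O[Si](C)(C)C(C)(C)C | intermediate
17 | vinylmagnesium bromide | C=C[Mg]Br | starting material
18 | 1-[2,5-bis(tert-butyldimethylsilyloxy)phenyl]prop-2-en-1-ol (racemic) | C=CC(O)c1cc(O[Si](C)(C)C(C)(C)C)ccc1O[Si](C)(C)C(C)(C)C | intermediate
19 | mixed anhydride of acid 14 with 2,4,6-trichlorobenzoic acid | CC(C)=CC[C@H](C[C@@H](C)CC(=O)OC(C)(C)C)C(=C)C(=O)OC(=O)c1c(Cl)cc(Cl)cc1Cl | intermediate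
20 | 7-tert-butyl 1-{1-[2,5-bis(tert-butyldimethylsilyloxy)phenyl]prop-2-en-1-yl} (3S,5R)-5-methyl-3-(3-methylbut-2-en-1-yl)-2-methylideneheptanedioate (both carbinol epimers) | CC(C)=CC[C@H](C[C@@H](C)CC(=O)OC(C)(C)C)C(=C)C(=O)OC(C=C)c1cc(O[Si](C)(C)C(C)(C)C)ccc1O[Si](C)(C)C(C)(C)C | intermediate
21 | tert-butyl (3R,5S)-5-{5-[2,5-bis(tert-butyldimethylsilyloxy)phenyl]-2-oxo-2,5-dihydrofuran-3-yl}-3,8-dimethylnon-7-enoate (both epimers at ring C5) | CC(C)=CC[C@H](C[C@@H](C)CC(=O)OC(C)(C)C)C1=CC(c2cc(O[Si](C)(C)C(C)(C)C)ccc2O[Si](C)(C)C(C)(C)C)OC1=O | intermediate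
22 | tert-butyl (3R,5S)-5-{5-[2,5-bis(tert-butyldimethylsilyloxy)phenyl]-2-hydroxy-2,5-dihydrofuran-3-yl}-3,8-dimethylnon-7-enoate (lactol, epimer mixture) | CC(C)=CC[C@H](C[C@@H](C)CC(=O)OC(C)(C)C)C1=CC(c2cc(O[Si](C)(C)C(C)(C)C)ccc2O[Si](C)(C)C(C)(C)C)OC1O | intermediate
23 | tert-butyl (3R,5S)-5-{5-[2,5-bis(tert-butyldimethylsilyloxy)phenyl]furan-3-yl}-3,8-dimethylnon-7-enoate | CC(C)=CC[C@H](C[C@@H](C)CC(=O)OC(C)(C)C)c1coc(-c2cc(O[Si](C)(C)C(C)(C)C)ccc2O[Si](C)(C)C(C)(C)C)c1 | intermediate
24 | trimethylsilyl (3R,5S)-5-{5-[2,5-bis(tert-butyldimethylsilyloxy)phenyl]furan-3-yl}-3,8-dimethylnon-7-enoate | CC(C)=CC[C@H](C[C@@H](C)CC(=O)O[Si](C)(C)C)c1coc(-c2cc(O[Si](C)(C)C(C)(C)C)ccc2O[Si](C)(C)C(C)(C)C)c1 | intermediate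
25 | (3R,5S)-5-{5-[2,5-bis(tert-butyldimethylsilyloxy)phenyl]furan-3-yl}-3,8-dimethylnon-7-enoic acid | CC(C)=CC[C@H](C[C@@H](C)CC(=O)O)c1coc(-c2cc(O[Si](C)(C)C(C)(C)C)ccc2O[Si](C)(C)C(C)(C)C)c1 | intermediate
26 | (3R,5S)-5-[5-(2,5-dihydroxyphenyl)furan-3-yl]-3,8-dimethylnon-7-enoic acid (CNP0531232.1) | CC(C)=CC[C@H](C[C@@H](C)CC(=O)O)c1coc(-c2cc(O)ccc2O)c1 | target

**Count**
Total steps: 15. Longest linear sequence: 13 (steps 1–8 and 11–15); steps 9 and 10 form the short branch.

**Steps most likely to fail**

Step 12. The ruthenium alkylidene formed at the vinyl group may fail to add to the hindered, electron-poor 1,1-disubstituted acrylate alkene, so that dimer formation through the vinyl groups and catalyst decay win over ring closure. The fallback moves the same C3=C4 closure to the allyl ether oxidation level, where the alkene is electron-neutral. It sets out from acid 14 and carbinol 18. Acid 14 is reduced through its isobutyl mixed carbonic anhydride with NaBH4 to tert-butyl (3R,5S)-5-(3-hydroxyprop-1-en-2-yl)-3,8-dimethylnon-7-enoate F1, which is acetylated to tert-butyl (3R,5S)-5-[3-(acetyloxy)prop-1-en-2-yl]-3,8-dimethylnon-7-enoate F2. Allylic etherification of F2 with the zinc alkoxide of 18 (Et2Zn, Pd(OAc)2, 2-(di-tert-butylphosphino)biphenyl, THF, rt), whose symmetrical 2-substituted allyl unit leaves no regiochemical question, should give tert-butyl (3R,5S)-5-[3-({1-[2,5-bis(tert-butyldimethylsilyloxy)phenyl]prop-2-en-1-yl}oxy)prop-1-en-2-yl]-3,8-dimethylnon-7-enoate F3. Ring-closing metathesis of F3 with the same ruthenium catalyst in CH2Cl2 at 40 °C gives tert-butyl (3R,5S)-5-{5-[2,5-bis(tert-butyldimethylsilyloxy)phenyl]-2,5-dihydrofuran-3-yl}-3,8-dimethylnon-7-enoate F4, and dehydrogenation of F4 with DDQ comes back to the route at furan 23.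

Step 6. Proton transfer from the malonate C–H to the basic ylide, followed by loss of malonate from the aldehyde enolate, may compete with olefination. The fallback builds the prenyl group without base in two operations. It sets out from aldehyde 8, which is methylenated under Takai–Lombardo conditions (Zn, CH2Br2, TiCl4, THF) to dimethyl 2-[(4R,6R)-8-(tert-butoxy)-6-methyl-8-oxooct-1-en-4-yl]propanedioate F5 (same spatial arrangement as 8; the descriptor at the branching carbon changes only through the priority rules). Cross-metathesis of F5 with 2-methylbut-2-ene and the second-generation Grubbs catalyst (H2IMes)(PCy3)Cl2Ru=CHPh comes back to the route at 11.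

Step 5. Slow iminium turnover and dienamine formation at C4 with this β-alkyl enal may lead to incomplete conversion and poor facial selectivity at chain C5, whose epimer would be hard to separate. The fallback replaces catalyst control by auxiliary control and sets out from aldehyde 4.
- Horner–Wadsworth–Emmons reaction of 4 with diethyl {2-oxo-2-[(4S)-2-oxo-4-phenyl-1,3-oxazolidin-3-yl]ethyl}phosphonate (LiCl, iPr2NEt, MeCN) gives tert-butyl (3R,5E)-3-methyl-7-oxo-7-[(4S)-2-oxo-4-phenyl-1,3-oxazolidin-3-yl]hept-5-enoate F6.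
- Conjugate addition of the allyl cuprate (CH2=CHCH2MgBr, CuBr·SMe2, THF, −78 °C) to the chelated imide, from the face opposite the phenyl group, gives tert-butyl (3R,5R)-3-methyl-5-{2-oxo-2-[(4S)-2-oxo-4-phenyl-1,3-oxazolidin-3-yl]ethyl}oct-7-enoate F7.
- Cross-metathesis with 2-methylbut-2-ene gives tert-butyl (3R,5S)-3,8-dimethyl-5-{2-oxo-2-[(4S)-2-oxo-4-phenyl-1,3-oxazolidin-3-yl]ethyl}non-7-enoate F8.
- LiBH4 removes the auxiliary reductively to tert-butyl (3R,5S)-5-(2-hydroxyethyl)-3,8-dimethylnon-7-enoate F9.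
- Dess–Martin oxidation gives tert-butyl (3R,5S)-3,8-dimethyl-5-(2-oxoethyl)non-7-enoate F10.
- α-Methylenation with Eschenmoser's salt and Et3N gives tert-butyl (3R,5S)-3,8-dimethyl-5-(3-oxoprop-1-en-2-yl)non-7-enoate F11.
- Pinnick oxidation (NaClO2, NaH2PO4, 2-methylbut-2-ene) comes back to the route at acid 14.

**Further compounds**
F1 | step 12 | tert-butyl (3R,5S)-5-(3-hydroxyprop-1-en-2-yl)-3,8-dimethylnon-7-enoate | CC(C)=CC[C@H](C[C@@H](C)CC(=O)OC(C)(C)C)C(=C)CO
F2 | step 12 | tert-butyl (3R,5S)-5-[3-(acetyloxy)prop-1-en-2-yl]-3,8-dimethylnon-7-enoate | CC(C)=CC[C@H](C[C@@H](C)CC(=O)OC(C)(C)C)C(=C)COC(C)=O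
F3 | step 12 | tert-butyl (3R,5S)-5-[3-({1-[2,5-bis(tert-butyldimethylsilyloxy)phenyl]prop-2-en-1-yl}oxy)prop-1-en-2-yl]-3,8-dimethylnon-7-enoate | CC(C)=CC[C@H](C[C@@H](C)CC(=O)OC(C)(C)C)C(=C)COC(C=C)c1cc(O[Si](C)(C)C(C)(C)C)ccc1O[Si](C)(C)C(C)(C)C
F4 | step 12 | tert-butyl (3R,5S)-5-{5-[2,5-bis(tert-butyldimethylsilyloxy)phenyl]-2,5-dihydrofuran-3-yl}-3,8-dimethylnon-7-enoate | CC(C)=CC[C@H](C[C@@H](C)CC(=O)OC(C)(C)C)C1=CC(c2cc(O[Si](C)(C)C(C)(C)C)ccc2O[Si](C)(C)C(C)(C)C)OC1
F5 | step 6 | dimethyl 2-[(4R,6R)-8-(tert-butoxy)-6-methyl-8-oxooct-1-en-4-yl]propanedioate | C=CC[C@H](C[C@@H](C)CC(=O)OC(C)(C)C)C(C(=O)OC)C(=O)OC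
F6 | step 5 | tert-butyl (3R,5E)-3-methyl-7-oxo-7-[(4S)-2-oxo-4-phenyl-1,3-oxazolidin-3-yl]hept-5-enoate | O=C(/C=C/C[C@@H](C)CC(=O)OC(C)(C)C)N1[C@@H](c2ccccc2)COC1=O
F7 | step 5 | tert-butyl (3R,5R)-3-methyl-5-{2-oxo-2-[(4S)-2-oxo-4-phenyl-1,3-oxazolidin-3-yl]ethyl}oct-7-enoate | C=CC[C@H](C[C@@H](C)CC(=O)OC(C)(C)C)CC(=O)N1[C@@H](c2ccccc2)COC1=O
F8 | step 5 | tert-butyl (3R,5S)-3,8-dimethyl-5-{2-oxo-2-[(4S)-2-oxo-4-phenyl-1,3-oxazolidin-3-yl]ethyl}non-7-enoate | CC(C)=CC[C@H](C[C@@H](C)CC(=O)OC(C)(C)C)CC(=O)N1[C@@H](c2ccccc2)COC1=O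
F9 | step 5 | tert-butyl (3R,5S)-5-(2-hydroxyethyl)-3,8-dimethylnon-7-enoate | CC(C)=CC[C@H](C[C@@H](C)CC(=O)OC(C)(C)C)CCO
F10 | step 5 | tert-butyl (3R,5S)-3,8-dimethyl-5-(2-oxoethyl)non-7-enoate | CC(C)=CC[C@H](C[C@@H](C)CC(=O)OC(C)(C)C)CC=O
F11 | step 5 | tert-butyl (3R,5S)-3,8-dimethyl-5-(3-oxoprop-1-en-2-yl)non-7-enoate | CC(C)=CC[C@H](C[C@@H](C)CC(=O)OC(C)(C)C)C(=C)C=O
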